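## The problem

The target is a cyclopent-3-ene in which every ring carbon is functionalised. C1 is a fully substituted carbinol that also carries the undecanoyl chain (ketone carbon C1', alkyl carbons C2'–C11'), C2 and C5 are acetoxy-bearing methines, and C3=C4 joins them. The ring therefore has to be built, and the C1–C1' junction between ring and chain is the one skeletal bond that does not come with a simple building block. There are three contiguous stereocentres; the two acetates are cis to each other and trans to the C1 hydroxyl, so the molecule is meso and only relative configuration has to be controlled. Once cis, the C2 and C5 oxygens screen one ring face and can send an incoming C1 oxygen to the other, provided C1 is oxygenated last; the cis relationship itself has to come from the first-formed ring carbinol steering the second. The groups that limit the reagents are the allylic acetates, which ionise, migrate or cleave under acid, base or soft-metal catalysis, and the tertiary α-ketol, which does not survive strong base. The enabling feature is that C1 is bonded to C1' and to both oxygenated carbons C2 and C5, which are bridged by C3=C4. With C2 and C5 as carbonyls and C1=C1' as an alkene, this array is a 2-alkylidenecyclopent-4-ene-1,3-dione, the isomer of a 4-alkynyl-4-hydroxycyclobutenone, so ring and junction can arise together from a strained four-membered ring by a 1,2-acyl shift.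

## Retrosynthesis

Target 12 is first simplified at C1. The C1–O bond and the C1' carbonyl oxygen are removed together, which leaves the trisubstituted exocyclic alkene C1=C1' of diacetate 11. This is preferred to hydroxylating an enolate of a C1–H ketone, which would expel a β-acetate, and to adding a C1' acyl anion equivalent to a ring ketone, which would require three ring oxygens to be told apart. Precursor 11 has two stereocentres instead of three and no ketol. The forward reaction must be a ketohydroxylation that puts the carbonyl on the hydrogen-bearing C1', attacks the face anti to both acetates, and prefers the trisubstituted alkene to the ring alkene.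

In 11 the two acetyl groups and the two carbinol C–H bonds are removed next, through cis-diol 10, to give dione 8. Oxidising allylic C–H bonds of a cyclopentene instead would offer no handle for the cis relationship, whereas hydride addition to 8 sets it by induction from the first carbinol in hydroxy enone 9. Dione 8 has no stereocentre and no protecting group. The forward reduction must be a 1,2-addition at both carbonyls of a doubly activated acceptor and must deliver the second hydride anti to the first oxygen.

Dione 8 is where the strained-ring logic applies. The C1–C2 bond (target numbering) is cut and C2 is reconnected to C5, which turns the five-membered ring into cyclobutenone 7 with C1 and C1' as an alkyne. The neighbouring cut, a Knoevenagel-type condensation forming C1=C1' on an existing five-membered ring, was set aside: with enolisable aliphatic aldehydes such condensations tend to run on to bis-adducts, and the ring partner is itself a fragile acceptor. The isomerisation needs only a catalyst and makes ring and junction at once. Precursor 7 is one ring size smaller and divides into a C4 and a C12 piece. The forward step, catalysed by Pd(O2CCF3)2, must shift the acyl and not the vinyl ring carbon and must run near room temperature, below the onset of electrocyclic opening of the cyclobutenone.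

Carbinol 7 is cut between the carbinol carbon and the alkyne, giving cyclobutenedione 4 and 1-dodecyne 5, the latter used as its lithium salt 6. Because 4 is symmetric there is no regiochemical question, and the new stereocentre is irrelevant since step 4 destroys it. Compound 5 is commercial and brings C1 and the whole chain. What is asked is a clean single 1,2-addition to a small, unhindered ene-dione at low temperature.

Dione 4 is not a practical article of commerce. It is traced to cyclobutane-1,2-dione 2 by loss of two hydrogens (α-bromination to 3, then dehydrobromination), and 2 to the commercial silyl enediol ether 1 by oxidative desilylation. Introducing the ring alkene before the acetylide addition is preferred to dehydrogenating a cyclobutanone later, for which precedent is thin. The forward steps must stay anhydrous and non-nucleophilic, because four-membered 1,2-diones ring-contract with water or hydroxide.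

## Roads not taken

Alternative 1: The C1–O bond and the C1' carbonyl are traced to the two double bonds of an exocyclic allene, A2.
- **Forward key step:** dimethyldioxirane epoxidises both allene double bonds, the ring-side one first and from the face anti to the silyloxy groups. Bu4NI then opens the bis-epoxide at C2', which releases the C1' carbonyl and the C1 hydroxyl, and Zn in acetic acid removes the iodine to give ketol A1.
- **Merits:** the allene is far more nucleophilic than the ring alkene, so the site-selectivity question of step 7 of the chosen plan does not arise; on this point the alternative is better. Both allene diastereomers converge on one product.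
- **Weak points:** A2 is no easier to reach than 11, since the cis-dioxygenated ring and the allene must be built first. The oxidation needs a stoichiometric dioxirane and a separate reduction in acid next to allylic silyl ethers. A1 still needs desilylation and acetylation on a sensitive α-ketol.
- **Comparison:** against the better oxidation selectivity, the chosen plan makes ring and junction in one catalytic step from two commercial pieces, carries the final acetates through the oxidation, and is several steps shorter.

Alternative 2: The ring bond between the carbonyl carbon C2 and the vinyl carbon C3 is cut, leading to the acyclic (Z)-vinyl iodide ester A4.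
- **Forward key step:** iodine–lithium exchange with t-BuLi gives a vinyllithium that attacks the ester carbon in a 5-exo-trig acyl substitution and closes cyclopentenone A3.
- **Merits:** the C1/C5 relationship is fixed before the ring exists. The alkyne is a latent C1' ketone whose unmasking is orthogonal to the ring alkene, so no two alkenes compete; here the alternative is better than the chosen plan.
- **Weak points:** A4 has two adjacent stereocentres, one a tertiary carbinol, that need a diastereoselective acyclic construction with no obvious control element. t-BuLi must be used beside an ester and a free tertiary hydroxyl, and the enone product is itself an acceptor for organolithiums. After ring closure three further selectivity problems remain: hydride reduction of the C2 ketone trans to the neighbouring hydroxyl, regioselective hydration of the internal alkyne toward C1', and silyl-to-acetyl exchange.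
- **Comparison:** the chosen plan has one uncertain site selectivity at the end, but no acyclic stereocontrol, no protecting-group exchange and roughly half the steps.

Alternative 3: Both C1–C2 and C1–C5 are cut in a (4+1) sense, giving 1-hydroxydodecan-2-one A6 and (Z)-but-2-enedial A7.
- **Forward key step:** the magnesium enediolate of A6 adds through its hydroxylated carbon to one aldehyde of A7 and, after re-enolisation, to the other, closing triol A5. Selective acetylation of the two secondary hydroxyls would finish the synthesis.
- **Merits:** it is by far the shortest route, with ring, junction and all three stereocentres made in one step and no redox adjustment. In step count it is clearly better than the chosen plan.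
- **Weak points:** A7 is configurationally and chemically labile (Z-to-E isomerisation, hydration, polymerisation) and is an excellent Michael acceptor for the enediolate. The second aldol must occur at the same, now crowded carbon and not at C3 of A6. Both aldols are reversible, and A5 can dehydrate toward a cyclopentadiene. The 2,5-cis/1-trans outcome rests on an unproven magnesium chelate, and no such double-aldol annulation is established.
- **Comparison:** the chosen plan is five steps longer, but each step belongs to an established reaction class and its stereocontrol rests on anti approach to a rigid ring.

Key step: step 4

Assumption: the target SMILES is read as the meso isomer (acetoxy groups cis to each other, C1 hydroxyl trans to both); being achiral, it is reached through racemic intermediates.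

Step 1  
Reactants: 1 1,2-bis(trimethylsilyloxy)cyclobutene  
Product: 2 cyclobutane-1,2-dione  
Conditions: Br2 (1.0 equiv), pentane, −60 °C to rt; crystallisation from pentane at −60 °C  
Reagents that add atoms: none  
Why: Oxidative desilylation of a silyl enediol ether: bromine adds to the electron-rich alkene and both silyl groups leave as Me3SiBr, unmasking the 1,2-dione under anhydrous conditions that avoid its ring contraction; no stereocentre is involved.

Step 2  
Reactants: 2 cyclobutane-1,2-dione  
Product: 4 cyclobut-3-ene-1,2-dione, via 3-bromocyclobutane-1,2-dione 3 (not isolated)  
Conditions: Br2 (1.0 equiv), CH2Cl2, 0 °C, dark; evaporation; Et3N (1.05 equiv), Et2O, −20 °C; filtration, used at once  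
Reagents that add atoms: none  
Why: Acid-catalysed α-bromination of the dione through its enol, then E1cB dehydrobromination: in 3 the C4 proton is α to one carbonyl and the bromide at C3 is β to it, so a weak amine base suffices; no stereocentre remains.

Step 3  
Reactants: 4 cyclobut-3-ene-1,2-dione; 5 1-dodecyne  
Product: 7 4-(dodec-1-yn-1-yl)-4-hydroxycyclobut-2-en-1-one (racemic), via lithium dodec-1-yn-1-ide 6 (not isolated)  
Conditions: 5, n-BuLi (1.0 equiv), THF, −78 °C; cannulated into 4 (1.1 equiv), THF, −78 °C; NH4Cl (aq.), −78 °C  
Reagents that add atoms: none  
Why: 1,2-Addition of a lithium acetylide to a cyclobutenedione carbonyl, a standard entry to 4-alkynyl-4-hydroxycyclobutenones; the dione is symmetric, inverse addition keeps it in excess so that the less electrophilic lithium alkoxide of 7 is not attacked again, and the new carbinol centre forms as a racemate that step 4 erases.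

Step 4  
Reactants: 7 4-(dodec-1-yn-1-yl)-4-hydroxycyclobut-2-en-1-one  
Product: 8 2-undecylidenecyclopent-4-ene-1,3-dione  
Conditions: Pd(O2CCF3)2 (5 mol %), THF, 23 °C, dark  
Reagents that add atoms: none  
Why: Pd(O2CCF3)2 (divalent palladium) binds the alkyne of 7 as an electrophilic π-complex, and the ring acyl carbon shifts from the carbinol carbon to the proximal alkyne carbon on the side opposite the metal, forming the C1–C2 bond of the target numbering while the carbinol carbon becomes the second carbonyl. The vinyl–palladium bond left at the distal carbon is cleaved by the trifluoroacetic acid released in the shift, which gives the exocyclic CH= and returns the catalyst. The closest known reaction type is this very one, the divalent-palladium-catalysed expansion of 4-alkynyl-4-hydroxycyclobutenones to 2-alkylidenecyclopent-4-ene-1,3-diones, a metal-triggered relative of the pinacol-type acyl shift by which 2-oxygenated cyclobutanones give cyclopentane-1,3-diones. The five-membered ring closes by ring expansion (1,2-shift, four to five) and not by an exo or endo cyclisation, driven by loss of cyclobutene strain and gain of a C=O bond. No stereocentre is formed: the carbinol centre of 7 is destroyed, and because the two ring carbonyls of 8 are equivalent the exocyclic alkene has no geometric isomers. The selectivity needed is migration of the acyl and not the vinyl ring carbon; the substrate secures it, since only the acyl shift leaves the new carbonyl conjugated to the ring alkene and gives the 1,3-dione, and acyl carbons are the preferred migrating groups in this family of α-ketol-type shifts. Room temperature and the absence of base keep 7 from thermal electrocyclic ring opening and 8 from oligomerising.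

Step 5  
Reactants: 8 2-undecylidenecyclopent-4-ene-1,3-dione  
Product: 10 (1R*,3S*)-2-undecylidenecyclopent-4-ene-1,3-diol (cis-diol; racemic), via 4-hydroxy-5-undecylidenecyclopent-2-en-1-one 9 (not isolated)  
Conditions: NaBH4 (2.2 equiv), CeCl3·7H2O (2.2 equiv), MeOH/THF, −78 °C; acetone, then pH 7 phosphate buffer  
Reagents that add atoms: none  
Why: Luche reduction: CeCl3 in methanol turns NaBH4 into hard methoxyborohydrides and activates the carbonyls, so both C=O groups are reduced 1,2 in preference to hydride addition at the doubly activated C1'. The first reduction gives 9, and the second hydride enters anti to its oxygen substituent, as in reductions of 4-oxygenated cyclopent-2-enones, which sets C2 and C5 cis.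

Step 6  
Reactants: 10 (1R*,3S*)-2-undecylidenecyclopent-4-ene-1,3-diol  
Product: 11 (1R*,3S*)-2-undecylidenecyclopent-4-ene-1,3-diyl diacetate (cis; racemic)  
Conditions: Ac2O (3 equiv), pyridine, DMAP (cat.), CH2Cl2, 0 °C  
Reagents that add atoms: acetic anhydride, CC(=O)OC(C)=O  
Why: Nucleophile-catalysed acetylation of secondary alcohols under buffered basic conditions that do not ionise the doubly allylic C–O bonds; the configuration at C2 and C5 is untouched.

Step 7  
Reactants: 11 (1R*,3S*)-2-undecylidenecyclopent-4-ene-1,3-diyl diacetate  
Product: 12 (1R,3S)-2-hydroxy-2-undecanoylcyclopent-4-ene-1,3-diyl diacetate, hydroxyl trans to both acetoxy groups (meso; the target)  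
Conditions: RuCl3 (1 mol %), KHSO5 (as 2KHSO5·KHSO4·K2SO4, limiting excess), NaHCO3, EtOAc/MeCN/H2O (6:6:1), 0 °C to rt  
Reagents that add atoms: potassium peroxymonosulfate (KHSO5), [K+].[O-]S(=O)(=O)OO  
Why: RuO4-catalysed ketohydroxylation of an alkene: RuO4, formed from RuCl3 and KHSO5, adds [3+2] to the more electron-rich trisubstituted C1=C1' alkene from the ring face anti to both acetoxy groups, and oxidative breakdown of the adduct leaves the carbonyl on the hydrogen-bearing C1' and the hydroxyl on C1. C1 is thereby set trans to both acetates by substrate shielding, and because C1' becomes trigonal the racemic 11 converges on the meso target.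

Compound list  
1 | 1,2-bis(trimethylsilyloxy)cyclobutene | C[Si](C)(C)OC1=C(O[Si](C)(C)C)CC1 | starting material  
2 | cyclobutane-1,2-dione | O=C1CCC1=O | intermediate  
3 | 3-bromocyclobutane-1,2-dione (racemic, one enantiomer drawn) | O=C1C[C@H](Br)C1=O | intermediate  
4 | cyclobut-3-ene-1,2-dione | O=C1C=CC1=O | intermediate  
5 | 1-dodecyne | CCCCCCCCCCC#C | starting material  
6 | lithium dodec-1-yn-1-ide | [Li]C#CCCCCCCCCCC | intermediate  
7 | 4-(dodec-1-yn-1-yl)-4-hydroxycyclobut-2-en-1-one (racemic, one enantiomer drawn) | CCCCCCCCCCC#C[C@]1(O)C=CC1=O | intermediate  
8 | 2-undecylidenecyclopent-4-ene-1,3-dione | CCCCCCCCCCC=C1C(=O)C=CC1=O | intermediate  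
9 | 4-hydroxy-5-undecylidenecyclopent-2-en-1-one (racemic; both alkene geometries form, the Z isomer drawn) | CCCCCCCCCC/C=C1/[C@@H](O)C=CC1=O | intermediate  
10 | (1R*,3S*)-2-undecylidenecyclopent-4-ene-1,3-diol (hydroxyls cis; racemic, one enantiomer drawn) | CCCCCCCCCC/C=C1/[C@@H](O)C=C[C@H]1O | intermediate  
11 | (1R*,3S*)-2-undecylidenecyclopent-4-ene-1,3-diyl diacetate (acetates cis; racemic, one enantiomer drawn) | CCCCCCCCCC/C=C1/[C@@H](OC(C)=O)C=C[C@H]1OC(C)=O | intermediate  
12 | (1R,3S)-2-hydroxy-2-undecanoylcyclopent-4-ene-1,3-diyl diacetate, acetates cis to each other and trans to the hydroxyl (meso) | CCCCCCCCCCC(=O)[C@@]1(O)[C@@H](OC(C)=O)C=C[C@H]1OC(C)=O | target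

Total steps: 7. Longest linear sequence: 7 steps (1 to 12); 5 enters at step 3.

Least certain steps

Step 4 (key step). The likely failure is loss of catalyst turnover together with oligomerisation. Both the unsubstituted cyclobutenone of 7 and the doubly activated dione 8 are strong acceptors, and the established examples of this expansion carry substituents on the ring alkene. If protonation of the vinyl–palladium bond lags, divalent palladium is reduced to the metal and the remaining 7 is consumed unselectively. Fallback, setting out from 7: the same acyl shift is triggered by a stoichiometric iodonium source, so that no turnover step is needed. N-Iodosuccinimide in CH2Cl2 at 0 °C should give 2-(1-iodoundecylidene)cyclopent-4-ene-1,3-dione F1. Luche reduction as in step 5 gives (1R*,3S*)-2-(1-iodoundecylidene)cyclopent-4-ene-1,3-diol F2. Radical hydrodeiodination (Bu3SnH, Et3B, air, toluene, 0 °C) then removes the iodine and the route is rejoined at 10.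

Step 7. The likely failure is poor site selectivity between the exocyclic and the ring alkene, which carry the same number of allylic acetoxy groups and are open from the same face, followed by over-oxidation of the ketol by the very reactive RuO4. Fallback, setting out from 11: the oxygenation is split into a dihydroxylation and a separate alcohol oxidation. OsO4 (2 mol %) with N-methylmorpholine N-oxide in acetone/H2O at 0 °C, stopped short of full conversion, is a milder and more discriminating electrophile. It should give (1R*,3S*)-2-hydroxy-2-(1-hydroxyundecyl)cyclopent-4-ene-1,3-diyl diacetate F3, with both new hydroxyls anti to the acetates. Dess–Martin periodinane (NaHCO3, CH2Cl2) then oxidises only the secondary carbinol and the route arrives at 12.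

Step 5. The likely failure is poor facial selectivity in the second hydride addition, since the only bias is the remote oxygen of 9, which would give the trans-diol beside 10; some conjugate reduction at C1' is also possible. Fallback, setting out from 8: the trans isomer (1R*,3R*)-2-undecylidenecyclopent-4-ene-1,3-diol F4 formed in the reduction is separated and not discarded. A Mitsunobu reaction with acetic acid (PPh3, diisopropyl azodicarboxylate, THF, 0 °C) inverts one carbinol and delivers it already acetylated, as cis-3-hydroxy-2-undecylidenecyclopent-4-en-1-yl acetate F5; inversion at either carbinol leads to the same racemic series. Acetylation of the remaining hydroxyl (Ac2O, pyridine) rejoins the route at 11.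

Step 3. The likely failure is conjugate addition and anionic oligomerisation of the small, unhindered ene-dione, double addition, and loss of 4 through its volatility and light sensitivity. Fallback, setting out from 2 and 6: the ring alkene is introduced after the ring expansion. Addition of 6 to 2 (THF, −78 °C) should give 2-(dodec-1-yn-1-yl)-2-hydroxycyclobutan-1-one F6. The Pd(O2CCF3)2-catalysed acyl shift, supported for saturated 2-oxygenated cyclobutanones by their pinacol-type acyl migrations, gives 2-undecylidenecyclopentane-1,3-dione F7. Dehydrogenation with IBX (DMSO, 60 °C) installs the C3=C4 alkene and rejoins the route at 8.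

## Further compounds

F1 | step 4 | 2-(1-iodoundecylidene)cyclopent-4-ene-1,3-dione | CCCCCCCCCCC(I)=C1C(=O)C=CC1=O  
F2 | step 4 | (1R*,3S*)-2-(1-iodoundecylidene)cyclopent-4-ene-1,3-diol (hydroxyls cis; racemic, one enantiomer drawn) | CCCCCCCCCC/C(I)=C1/[C@@H](O)C=C[C@H]1O  
F3 | step 7 | (1R*,3S*)-2-hydroxy-2-(1-hydroxyundecyl)cyclopent-4-ene-1,3-diyl diacetate, both new hydroxyls anti to the acetates (racemic, one enantiomer drawn) | CCCCCCCCCC[C@H](O)[C@@]1(O)[C@@H](OC(C)=O)C=C[C@H]1OC(C)=O  
F4 | step 5 | (1R*,3R*)-2-undecylidenecyclopent-4-ene-1,3-diol (hydroxyls trans; racemic, one enantiomer drawn) | CCCCCCCCCC/C=C1/[C@@H](O)C=C[C@@H]1O  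
F5 | step 5 | cis-3-hydroxy-2-undecylidenecyclopent-4-en-1-yl acetate (racemic; regioisomer with the acetate remote from the chain drawn) | CCCCCCCCCC/C=C1/[C@@H](OC(C)=O)C=C[C@H]1O  
F6 | step 3 | 2-(dodec-1-yn-1-yl)-2-hydroxycyclobutan-1-one (racemic, one enantiomer drawn) | CCCCCCCCCCC#C[C@]1(O)CCC1=O  
F7 | step 3 | 2-undecylidenecyclopentane-1,3-dione | CCCCCCCCCCC=C1C(=O)CCC1=O  
A1 | alternative 1 | 1-[cis-2,5-bis(tert-butyldimethylsilyloxy)-1-hydroxycyclopent-3-en-1-yl]undecan-1-one, hydroxyl trans to both silyloxy groups (meso) | CCCCCCCCCCC(=O)[C@@]1(O)[C@@H](O[Si](C)(C)C(C)(C)C)C=C[C@H]1O[Si](C)(C)C(C)(C)C  
A2 | alternative 1 | cis-3,5-bis(tert-butyldimethylsilyloxy)-4-(undec-1-en-1-ylidene)cyclopent-1-ene (either allene diastereomer) | CCCCCCCCCC=C=C1[C@@H](O[Si](C)(C)C(C)(C)C)C=C[C@H]1O[Si](C)(C)C(C)(C)C  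
A3 | alternative 2 | 4-(tert-butyldimethylsilyloxy)-5-hydroxy-5-(undec-1-yn-1-yl)cyclopent-2-en-1-one, hydroxyl trans to silyloxy (racemic, one enantiomer drawn) | CCCCCCCCCC#C[C@@]1(O)C(=O)C=C[C@H]1O[Si](C)(C)C(C)(C)C  
A4 | alternative 2 | methyl (Z)-3-(tert-butyldimethylsilyloxy)-2-hydroxy-5-iodo-2-(undec-1-yn-1-yl)pent-4-enoate, relative configuration as in A3 (racemic, one enantiomer drawn) | CCCCCCCCCC#C[C@@](O)(C(=O)OC)[C@H](O[Si](C)(C)C(C)(C)C)/C=C\I  
A5 | alternative 3 | 1-(1,2,5-trihydroxycyclopent-3-en-1-yl)undecan-1-one, 2,5-cis with the C1 hydroxyl trans to both (meso) | CCCCCCCCCCC(=O)[C@@]1(O)[C@@H](O)C=C[C@H]1O  
A6 | alternative 3 | 1-hydroxydodecan-2-one | CCCCCCCCCCC(=O)CO  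
A7 | alternative 3 | (Z)-but-2-enedial | O=C/C=C\C=O  
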